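## Retrosynthetic overview

1. Target ⇒ isofraxidin (bought coumarin) + a 3β-silyloxy-9-epi-drimenol; the aryl ether is made by Mitsunobu coupling and the acetate goes on last.
2. The C9–C11 bond and the C9 stereocentre ⇐ [2,3]-sigmatropic Still–Wittig shift of the 7α-(stannylmethyl) ether of an 11-nordrim-8-en-7-ol (suprafacial delivery to the α face).
3. That allylic alcohol ⇐ 8-methyl-Δ8-7-ketone ⇐ decalin-7-one ⇐ oxidative excision of an isopropenyl group.
4. Decalin ⇐ Robinson annulation of (5S)-dihydrocarvone with ethyl vinyl ketone, then reductive gem-dimethylation and 3-ketone reduction.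
5. Ring order: ring B is bought as (S)-carvone, ring A is annulated onto it, the coumarin rings are bought.

Assumption: drimane numbering and α/β descriptors (β = face of the C10 methyl) are used for all decalins; the target SMILES is read as 3β-OAc, 5α-H, 9β-H (C11 α), 10β-Me.

## Route

Step 1
Reactants: 1 (S)-(+)-carvone
Product: 2 (5S)-dihydrocarvone (C2 epimer mixture)
Conditions: LiBH(s-Bu)3, THF, −78 °C; then H2O
Reagents that add atoms: none
Why: Conjugate (1,4) hydride reduction of the enone leaves the isolated isopropenyl group and the bought C5 stereocentre untouched, and the new C2 centre is an epimer mixture that is erased in the next step.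

Step 2
Reactants: 2 (5S)-dihydrocarvone; 3 ethyl vinyl ketone
Product: 6 (+)-10-epi-α-cyperone [(4aS,7S)-enone], via Michael adduct 4 (not isolated), via ketol 5 (not isolated)
Conditions: KOH (cat.), EtOH, 0 °C → rt; then reflux
Reagents that add atoms: none
Why: Robinson annulation in which the more substituted enolate adds to the vinyl ketone by axial attack cis to the equatorial isopropenyl group, so the new quaternary methyl (C10) ends trans to the isopropenyl group, and aldol condensation then closes ring A.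

Step 3
Reactants: 6 (+)-10-epi-α-cyperone
Product: 8 7α-isopropenyl-4,4,10β-trimethyl-5α-decalin-3-one, via lithium enolate 7 (not isolated)
Conditions: Li, NH3(l)/THF, t-BuOH (1 equiv), −78 °C; then MeI, −78 °C → rt
Reagents that add atoms: methyl iodide, CI
Why: Dissolving-metal enone reduction protonates C5 axially to give the trans-fused enolate (5α-H anti to the 10β-methyl), which MeI alkylates regiospecifically at C4 (reductive alkylation) while the isolated alkene survives.

Step 4
Reactants: 8 7α-isopropenyl-4,4,10β-trimethyl-5α-decalin-3-one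
Product: 9 7α-isopropenyl-4,4,10β-trimethyl-5α-decalin-3β-ol
Conditions: NaBH4, MeOH, 0 °C
Reagents that add atoms: none
Why: Hydride reduction of the hindered 4,4-dimethyl-3-ketone occurs by axial attack from the α face, away from the axial 4β-methyl, giving the equatorial 3β-alcohol.

Step 5
Reactants: 9 7α-isopropenyl-4,4,10β-trimethyl-5α-decalin-3β-ol
Product: 10 3β-TBS ether of 9
Conditions: TBSOTf, 2,6-lutidine, CH2Cl2, 0 °C → rt
Reagents that add atoms: tert-butyldimethylsilyl triflate, CC(C)(C)[Si](C)(C)OS(=O)(=O)C(F)(F)F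
Why: Silyl ether protection with the reactive silyl triflate covers the hindered secondary alcohol for the basic steps ahead without touching a stereocentre.

Step 6
Reactants: 10 3β-TBS ether
Product: 13 3β-TBSO-4,4,10β-trimethyl-5α-decalin-7-one, via methoxy hydroperoxide 11 (not isolated), via TEMPO alkoxyamine 12 (not isolated)
Conditions: O3, MeOH/CH2Cl2, −78 °C; then TEMPO, FeSO4·7H2O, 0 °C → rt; then mCPBA, rt
Reagents that add atoms: TEMPO, CC1(C)CCCC(C)(C)N1[O] (its O becomes the ketone O); ozone, [O-][O+]=O, methanol, CO (their atoms stay only in 11)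
Why: Oxodealkenylation, in which ozonolysis in methanol gives the α-methoxy hydroperoxide, divalent iron cleaves the O–O bond, β-scission of the alkoxy radical expels methyl acetate, TEMPO traps the C7 radical and peracid oxidation of the alkoxyamine releases the C7 ketone, deliberately erasing the C7 centre.

Step 7
Reactants: 13 3β-TBSO-4,4,10β-trimethyl-5α-decalin-7-one
Product: 15 3β-TBSO-4,4,8,10β-tetramethyl-5α-decalin-7-one (C8 epimers), via lithium enolate 14 (not isolated)
Conditions: LiN(i-Pr)2, THF, −78 °C; then MeI, −78 → 0 °C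
Reagents that add atoms: methyl iodide, CI
Why: Kinetic enolate alkylation in which deprotonation is expected at C8 and not at C6 (as in 3-keto-5α-steroids, helped here by the neighbouring gem-dimethyl group shielding C6), and the C8 configuration is irrelevant because C8 becomes sp2.

Step 8
Reactants: 15 3β-TBSO-4,4,8,10β-tetramethyl-5α-decalin-7-one
Product: 16 3β-TBSO-11-nordrim-8-en-7-one
Conditions: IBX, DMSO/toluene, 70 °C
Reagents that add atoms: none
Why: IBX-mediated α,β-dehydrogenation through the more substituted enol introduces the C8=C9 double bond and gives the 2-methylcyclohexenone-type enone.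

Step 9
Reactants: 16 3β-TBSO-11-nordrim-8-en-7-one
Product: 17 3β-TBSO-11-nordrim-8-en-7β-ol
Conditions: NaBH4, CeCl3·7H2O, MeOH, −40 °C
Reagents that add atoms: none
Why: Luche 1,2-reduction in which the small hydride adds axially from the α face of the enone carbonyl, giving the pseudoequatorial 7β-allylic alcohol.

Step 10
Reactants: 17 3β-TBSO-11-nordrim-8-en-7β-ol
Product: 19 3β-TBSO-11-nordrim-8-en-7α-ol, via nitrobenzoate ester 18 (not isolated)
Conditions: 4-O2NC6H4CO2H, PPh3, DIAD, THF, 0 °C → rt; then K2CO3, MeOH, rt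
Reagents that add atoms: 4-nitrobenzoic acid, OC(=O)c1ccc(cc1)[N+](=O)[O-] (its O stays on C7)
Why: Mitsunobu reaction with SN2 inversion at the allylic C7, followed by methanolysis of the ester, gives the pseudoaxial 7α-alcohol needed for α-face delivery.

Step 11
Reactants: 19 3β-TBSO-11-nordrim-8-en-7α-ol
Product: 20 7α-[(tributylstannyl)methoxy] ether of 19
Conditions: KH, THF, 0 °C; then Bu3SnCH2I, rt
Reagents that add atoms: tributyl(iodomethyl)stannane, CCCC[Sn](CCCC)(CCCC)CI
Why: Williamson etherification of the potassium alkoxide with the iodomethylstannane proceeds with retention at C7 and gives the Still–Wittig precursor.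

Step 12
Reactants: 20 7α-[(tributylstannyl)methoxy] ether
Product: 22 3β-TBSO-9-epi-drimenol (3β-TBSO-drim-7-en-11-ol with 9β-H), via lithiomethyl ether 21 (not isolated)
Conditions: n-BuLi, THF, −78 → −20 °C; then H2O
Reagents that add atoms: none
Why: Tin–lithium exchange gives the α-alkoxymethyl carbanion, which undergoes a suprafacial [2,3]-sigmatropic Still–Wittig shift from the pseudoaxial 7α-oxygen to the α face of C9 (anti to the C10 methyl), forming the C9–C11 bond with 9β-H and moving the double bond to C7=C8.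

Step 13
Reactants: 22 3β-TBSO-9-epi-drimenol; 23 isofraxidin
Product: 24 7-O-(3β-TBSO-9-epi-drim-7-en-11-yl)isofraxidin
Conditions: PPh3, DIAD, THF, 0 °C → rt
Reagents that add atoms: none
Why: Mitsunobu etherification of the primary alcohol with the acidic phenol of isofraxidin forms the aryl alkyl ether without touching a stereocentre.

Step 14
Reactants: 24 7-O-(3β-TBSO-9-epi-drim-7-en-11-yl)isofraxidin
Product: 25 7-O-(3β-hydroxy-9-epi-drim-7-en-11-yl)isofraxidin
Conditions: HF·pyridine, THF/pyridine, 0 °C → rt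
Reagents that add atoms: none
Why: Fluoride-mediated desilylation under buffered conditions frees the 3β-alcohol without isomerising the C7=C8 double bond or opening the coumarin lactone.

Step 15
Reactants: 25 7-O-(3β-hydroxy-9-epi-drim-7-en-11-yl)isofraxidin
Product: 26 target CNP0285931.2
Conditions: Ac2O, pyridine, DMAP (cat.), CH2Cl2, rt
Reagents that add atoms: acetic anhydride, CC(=O)OC(C)=O
Why: DMAP-catalysed O-acylation of the equatorial secondary alcohol gives the 3β-acetate with retention.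

## Compound list

1 | (S)-(+)-carvone, (5S)-2-methyl-5-(prop-1-en-2-yl)cyclohex-2-en-1-one | CC1=CC[C@@H](CC1=O)C(C)=C | starting material
2 | (5S)-dihydrocarvone, (2RS,5S)-2-methyl-5-(prop-1-en-2-yl)cyclohexan-1-one | CC1CC[C@@H](CC1=O)C(C)=C | intermediate
3 | ethyl vinyl ketone (pent-1-en-3-one) | CCC(=O)C=C | starting material
4 | Michael adduct, (2S,5S)-2-methyl-2-(3-oxopentyl)-5-(prop-1-en-2-yl)cyclohexan-1-one | CCC(=O)CC[C@]1(C)CC[C@H](C(C)=C)CC1=O | intermediate
5 | ketol, 5-hydroxy-4,10β-dimethyl-7α-isopropenyldecalin-3-one (C4/C5 not assigned) | CC1C(=O)CC[C@]2(C)CC[C@H](C(C)=C)CC12O | intermediate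
6 | (+)-10-epi-α-cyperone, (4aS,7S)-1,4a-dimethyl-7-(prop-1-en-2-yl)-4,4a,5,6,7,8-hexahydronaphthalen-2(3H)-one (10β-Me, 7α-isopropenyl) | CC1=C2C[C@@H](C(C)=C)CC[C@@]2(C)CCC1=O | intermediate
7 | lithium enolate, lithium 7α-isopropenyl-4,10β-dimethyl-5α-octal-3-en-3-olate | [Li+].CC1=C([O-])CC[C@]2(C)CC[C@H](C(C)=C)C[C@@H]12 | intermediate
8 | 7α-isopropenyl-4,4,10β-trimethyl-5α-decalin-3-one (trans-fused) | CC1(C)C(=O)CC[C@]2(C)CC[C@H](C(C)=C)C[C@@H]12 | intermediate
9 | 7α-isopropenyl-4,4,10β-trimethyl-5α-decalin-3β-ol | CC1(C)[C@@H](O)CC[C@]2(C)CC[C@H](C(C)=C)C[C@@H]12 | intermediate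
10 | 3β-(tert-butyldimethylsilyloxy)-7α-isopropenyl-4,4,10β-trimethyl-5α-decalin | CC1(C)[C@@H](O[Si](C)(C)C(C)(C)C)CC[C@]2(C)CC[C@H](C(C)=C)C[C@@H]12 | intermediate
11 | methoxy hydroperoxide, 3β-TBSO-7α-(1-hydroperoxy-1-methoxyethyl)-4,4,10β-trimethyl-5α-decalin | CC1(C)[C@@H](O[Si](C)(C)C(C)(C)C)CC[C@]2(C)CC[C@H](C(C)(OC)OO)C[C@@H]12 | intermediate
12 | TEMPO alkoxyamine, 3β-TBSO-7-(2,2,6,6-tetramethylpiperidin-1-yloxy)-4,4,10β-trimethyl-5α-decalin (C7 epimers) | CC1(C)[C@@H](O[Si](C)(C)C(C)(C)C)CC[C@]2(C)CCC(ON3C(C)(C)CCCC3(C)C)C[C@@H]12 | intermediate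
13 | 3β-TBSO-4,4,10β-trimethyl-5α-decalin-7-one (3β-silyloxy-11,12-dinordriman-7-one) | CC1(C)[C@@H](O[Si](C)(C)C(C)(C)C)CC[C@]2(C)CCC(=O)C[C@@H]12 | intermediate
14 | lithium Δ7-enolate of 13 | [Li+].CC1(C)[C@@H](O[Si](C)(C)C(C)(C)C)CC[C@]2(C)CC=C([O-])C[C@@H]12 | intermediate
15 | 3β-TBSO-4,4,8,10β-tetramethyl-5α-decalin-7-one (3β-silyloxy-11-nordriman-7-one, C8 epimers) | CC1(C)[C@@H](O[Si](C)(C)C(C)(C)C)CC[C@]2(C)CC(C)C(=O)C[C@@H]12 | intermediate
16 | 3β-TBSO-11-nordrim-8-en-7-one | CC1(C)[C@@H](O[Si](C)(C)C(C)(C)C)CC[C@]2(C)C=C(C)C(=O)C[C@@H]12 | intermediate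
17 | 3β-TBSO-11-nordrim-8-en-7β-ol | CC1(C)[C@@H](O[Si](C)(C)C(C)(C)C)CC[C@]2(C)C=C(C)[C@@H](O)C[C@@H]12 | intermediate
18 | 3β-TBSO-11-nordrim-8-en-7α-yl 4-nitrobenzoate | CC1(C)[C@@H](O[Si](C)(C)C(C)(C)C)CC[C@]2(C)C=C(C)[C@H](OC(=O)c3ccc(cc3)[N+](=O)[O-])C[C@@H]12 | intermediate
19 | 3β-TBSO-11-nordrim-8-en-7α-ol | CC1(C)[C@@H](O[Si](C)(C)C(C)(C)C)CC[C@]2(C)C=C(C)[C@H](O)C[C@@H]12 | intermediate
20 | 3β-TBSO-7α-[(tributylstannyl)methoxy]-11-nordrim-8-ene | CC1(C)[C@@H](O[Si](C)(C)C(C)(C)C)CC[C@]2(C)C=C(C)[C@H](OC[Sn](CCCC)(CCCC)CCCC)C[C@@H]12 | intermediate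
21 | 3β-TBSO-7α-(lithiomethoxy)-11-nordrim-8-ene | CC1(C)[C@@H](O[Si](C)(C)C(C)(C)C)CC[C@]2(C)C=C(C)[C@H](OC[Li])C[C@@H]12 | intermediate
22 | 3β-TBSO-9-epi-drimenol, 3β-TBSO-drim-7-en-11-ol with 9β-H (CH2OH α) | OC[C@@H]1C(C)=CC[C@H]2C(C)(C)[C@@H](O[Si](C)(C)C(C)(C)C)CC[C@]12C | intermediate
23 | isofraxidin (7-hydroxy-6,8-dimethoxycoumarin) | COc1cc2ccc(=O)oc2c(OC)c1O | starting material
24 | 7-O-(3β-TBSO-9-epi-drim-7-en-11-yl)isofraxidin | COc1cc2ccc(=O)oc2c(OC)c1OC[C@@H]1C(C)=CC[C@H]2C(C)(C)[C@@H](O[Si](C)(C)C(C)(C)C)CC[C@]12C | intermediate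
25 | 7-O-(3β-hydroxy-9-epi-drim-7-en-11-yl)isofraxidin | COc1cc2ccc(=O)oc2c(OC)c1OC[C@@H]1C(C)=CC[C@H]2C(C)(C)[C@@H](O)CC[C@]12C | intermediate
26 | CNP0285931.2, 7-O-(3β-acetoxy-9-epi-drim-7-en-11-yl)isofraxidin | COc1cc2ccc(=O)oc2c(OC)c1OC[C@@H]1C(C)=CC[C@H]2C(C)(C)[C@@H](OC(C)=O)CC[C@]12C | target

## Step count and risks

Total step count: 15. Longest linear sequence: 15 steps (1 → 26); 3 and 23 are bought and enter directly.

Most likely to fail:

Step 7 (regioselective mono-methylation at C8). If C6/C8 mixtures or dimethylation dominate, the methyl group is brought in as a methylene instead. The fallback sets out from 13: Mannich-type α-methylenation (paraformaldehyde, N-methylanilinium trifluoroacetate, THF, reflux) gives the 8-methylene-7-ketone F1. RhCl3·3H2O in hot ethanol then moves the exocyclic double bond into the ring, and the fallback comes back to the route at enone 16, so step 8 is bypassed as well.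

Step 10 (Mitsunobu inversion of a hindered allylic alcohol; elimination or SN2′ may compete). The fallback sets out from enone 16 and needs no C7 carbinol. CuI-catalysed 1,4-addition of (i-PrO)Me2SiCH2MgCl attacks C9 axially on the α face, anti to the C10 methyl; trapping the enolate with Comins' reagent gives the enol triflate F2. Reduction of the triflate (Pd(OAc)2, PPh3, HCO2H, Et3N) gives the C7=C8 alkene F3, and Tamao–Fleming oxidation (H2O2, KF, KHCO3) of the C–Si bond returns to the route at alcohol 22.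

Step 12 (Still–Wittig shift onto C9 next to the quaternary C10; [1,2]-shift or simple protonation of the carbanion may compete). The fallback sets out from 19 and makes the same bond by a tin-free carbene-type [2,3] shift. Heating 19 with Me2NCH(OMe)2 in xylene at 140 °C gives the 9α-(N,N-dimethylcarboxamide) F4 with the double bond already at C7=C8. LiBHEt3 reduces the amide to the primary alcohol, coming back to the route at 22.

Further compounds
F1 | step 7 | 3β-TBSO-8-methylene-4,4,10β-trimethyl-5α-decalin-7-one | CC1(C)[C@@H](O[Si](C)(C)C(C)(C)C)CC[C@]2(C)CC(=C)C(=O)C[C@@H]12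
F2 | step 10 | 3β-TBSO-11-[isopropoxy(dimethyl)silyl]-9-epi-drim-7-en-7-yl triflate | CC(C)O[Si](C)(C)C[C@@H]1C(C)=C(OS(=O)(=O)C(F)(F)F)C[C@H]2C(C)(C)[C@@H](O[Si](C)(C)C(C)(C)C)CC[C@]12C
F3 | step 10 | 3β-TBSO-11-[isopropoxy(dimethyl)silyl]-9-epi-drim-7-ene | CC(C)O[Si](C)(C)C[C@@H]1C(C)=CC[C@H]2C(C)(C)[C@@H](O[Si](C)(C)C(C)(C)C)CC[C@]12C
F4 | step 12 | 3β-TBSO-9-epi-drim-7-en-11-oic acid N,N-dimethylamide | CN(C)C(=O)[C@@H]1C(C)=CC[C@H]2C(C)(C)[C@@H](O[Si](C)(C)C(C)(C)C)CC[C@]12C
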